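Numbering used throughout (germacrane): ring carbons C1–C10; C11–C13 are the acrylate carbons of the lactone (C12 carbonyl, C13 methylene); C14 is the formyl carbon on C10; C15 is the hydroxymethyl carbon on C4. α/β refer to the usual germacranolide drawing (H-7 α).

Remark: enals 17 and 18 are written as the E isomers; the Z isomers would serve equally, because C1 is sp3 in intermediate 19 and the C1=C10 geometry is set anew in step 13.

## The problem

The target is a germacran-12,6α-olide: a ten-membered carbocycle (C1–C10) trans-fused at C6–C7 to an α-methylene-γ-butyrolactone (O–C6–C7–C11–C12). Both ring double bonds, C1=C10 and C4=C5, are cis within the ring (E by CIP only because of the CHO and CH2OH groups), so the ring is a (Z,Z)-cyclodeca-1,5-diene. Closing this ring is the hardest task, and sigmatropic ring expansions are of little help because they deliver trans ring olefins. Four contiguous stereocentres (6R,7S,8S,9S) carry O, C, O, O; H-6/H-7 are trans, H-7/H-8 are cis (the contra-steric relation), and the C8/C9 diol is threo. O8 and O9 bear different acyl groups, (S)-2-methylbutanoyl and acetyl, so the two oxygens must be told apart and then kept from exchanging by 1,2-acyl shift. The α-methylene lactone, the enal with an allylic acetate next to it (C9), and the two esters rule out strong bases and nucleophiles late in the route. The feature that opens the key step: C8 and C9 are neighbouring carbinol carbons, and C9 sits on the olefinic carbon C10, which carries a second oxygenated one-carbon arm (C14). The unit C14–C10(=C1)–C9 is therefore the skeleton of a 2-(oxymethyl)alk-2-enal whose two arms are interchangeable, and reductive umpolung of that enal at C9 with addition to a C8 aldehyde would close the ring between the two carbinol carbons.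

## Retrosynthesis

**From 28 back to 20 and 21 (no C–C bond cut).** Taken away in turn are the C15 silyl ether (27), the C9 acetate (26), the C14 aldehyde oxidation level (25), the two triethylsilyl ethers (24), the 11(13) double bond as its dimethylamine adduct (22), and the C8 ester (20 + acid 21). The order is dictated by differentiation: O8 is acylated while O9 is still silylated. Compound 20 holds the whole carbon skeleton and all four ring stereocentres; the forward steps ask only for chemoselectivity (primary against secondary OH, triethylsilyl against tert-butyldiphenylsilyl).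

**Key cut, C8–C9: 20 to dialdehyde 18.** A cut at C6–C7 or C7–C8 (allyl metal plus aldehyde) or at C9–C10 (vinyl metal plus aldehyde) leaves the diol array to be built and differentiated beforehand. The C8–C9 cut removes both carbinol centres and the ring at once, and 18 keeps only C6, C7 and the temporary C11 centre. The forward reaction, a CrCl2/Et3SiCl pinacol-type cross-coupling of the enal with the saturated aldehyde, must close a ten-membered ring and give the syn diol, the right face at C8 and a cis C1=C10 bond. It delivers O9 silylated and O8 free.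

**18 back to 15 (functional group unveiling).** The two arms on C10 (C9, C14) are carried as one acetonide and C8 as a dioxolane; one acid step frees all three (16). Mono-oxidation of the symmetric-looking allylic diol gives 17, and silylation gives 18. No selective protection is needed, since either arm may become C9.

**C4=C5: 15 back to aldehyde 12 and ylide 6.** A Wittig reaction with an α-branched formyl ylide puts CHO (C15) trans to C6, which is the ring-cis geometry. Reduction and silylation follow (13, 14, 15). A C3–C4 or C2–C3 coupling would have to build the trisubstituted olefin separately. Aldehyde 12 has three stereocentres on a five-membered ring; 6 is achiral.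

**C7–C8 and C11–C13: 12 back to butenolide 7.** C8 enters as a 1,3-dioxolan-2-yl radical anti to the C6 substituent (9), and C13 as a Mannich base (11) that serves as the masked α-methylene group until step 15. A cuprate route would need a formyl anion equivalent and a separate α-functionalisation. C6 comes from the chiral pool.

**C1=C10 and C4–C15: 6 back to 1 and 2.** A Wittig reaction of the symmetric ketone 2 with the mono-ylide of bis-phosphonium salt 1 gives 4 with no geometry to control. Formylation of the ylide of 4 then adds C15.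

## Roads not taken

Alternative 1: The most obvious cut is C6–C7 together with the lactone C12–O bond. Forward, the ω-formyl allylic bromide A1 would undergo an intramolecular Nozaki–Hiyama–Kishi or Barbier allylation (CrCl2 or Zn), and the homoallylic alkoxide would lactonise, closing both rings. The chosen plan is better for four reasons.
- A1 must already contain C8 and C9 with both esters, or two orthogonal protecting groups, made in separate stereoselective steps.
- The C8 acyloxy group lies in the vinylogous β-position of the allyl metal (M–C13–C11=C7–C8–O), so reductive 1,4-elimination to a diene competes.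
- The C6 aldehyde is a Z-configured β,β-disubstituted enal, geometrically labile and weakly electrophilic.
- The closed transition state from the Z bromide leads to the cis-lactone series, whereas the target is trans.

Alternative 2: Cut C1=C10 and close it by ring-closing metathesis of diene A2 with the second-generation Grubbs catalyst. This would form a trisubstituted olefin in a ten-membered ring from a 1,1-disubstituted alkene flanked by an allylic acetate. Ring strain alone would control the geometry, the α-methylene lactone is a third reactive alkene, and dimerisation competes. All four stereocentres and both esters must also be in place beforehand, so the ring closure solves nothing but the ring.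

Alternative 3: A skeletal route would break the C5–C10 bond of a cyclohexane in an anionic oxy-Cope rearrangement of the 1,2-dialkenylcyclohexanol A3, giving cyclodecenone A4. The chair transition state gives a ring-trans C4=C5 bond; a (Z,Z)-cyclodeca-1,5-diene would need a boat. C10 arrives as a ketone without C14, so an enol triflate with the right regiochemistry and geometry plus a carbonylation would have to follow. A3 is a cyclohexane substituted on all six carbons, longer to make than the whole chosen route. The same geometric limit applies to a photochemical [2+2]/cycloreversion sequence of a cyclobutene with a cyclohexenone.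

Key step: step 13

## Route

Step 1
Reactants: 1 butane-1,4-diylbis(triphenylphosphonium) dibromide; 2 2,2-dimethyl-1,3-dioxan-5-one
Product: 4 [4-(2,2-dimethyl-1,3-dioxan-5-ylidene)butyl]triphenylphosphonium bromide, via mono-ylide 3 (not isolated)
Conditions: 1 (1.5 equiv), KN(SiMe3)2 (1.5 equiv), THF, −78 to 0 °C; then 2, 0 °C to rt
Reagents that add atoms: none
Why: Wittig olefination of the ketone by the mono-ylide of the bis-phosphonium salt (the monocationic ylide is less acidic than the dication, which favours single deprotonation); C10 carries two identical CH2O arms, so the new C1=C10 bond has no geometry to control.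

Step 2
Reactants: 4
Product: 6 5-(2,2-dimethyl-1,3-dioxan-5-ylidene)-2-(triphenyl-λ5-phosphanylidene)pentanal, via ylide 5 (not isolated)
Conditions: KOt-Bu (2.1 equiv), THF, 0 °C; then HCO2Et, 0 °C to rt
Reagents that add atoms: ethyl formate, CCOC=O
Why: C-formylation of a non-stabilised ylide by a formate ester should give the stabilised α-formyl ylide after loss of ethoxide and proton transfer; this puts C15 on C4 at the aldehyde level.

Step 3
Reactants: 7 (S)-5-(hydroxymethyl)furan-2(5H)-one
Product: 8 (S)-5-{[(triethylsilyl)oxy]methyl}furan-2(5H)-one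
Conditions: Et3SiCl, imidazole, CH2Cl2, 0 °C
Reagents that add atoms: chlorotriethylsilane, CC[Si](Cl)(CC)CC
Why: Silylation of the primary alcohol; the stereocentre (C6 of the target) comes from the chiral pool, and the triethylsilyl ether can be oxidised directly in step 6.

Step 4
Reactants: 8
Product: 9 (4S,5S)-4-(1,3-dioxolan-2-yl)-5-{[(triethylsilyl)oxy]methyl}oxolan-2-one
Conditions: hν (350 nm), Ph2CO (0.2 equiv), 1,3-dioxolane (solvent), rt, degassed
Reagents that add atoms: 1,3-dioxolane, C1COCO1
Why: Benzophenone-sensitised radical conjugate addition: triplet benzophenone abstracts H-2 of dioxolane and the nucleophilic dioxolanyl radical adds to the β-carbon of the butenolide anti to the C6 substituent, which sets C7 trans to C6 and attaches C8 as a masked aldehyde.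

Step 5
Reactants: 9
Product: 11 (3R,4S,5S)-3-[(dimethylamino)methyl]-4-(1,3-dioxolan-2-yl)-5-{[(triethylsilyl)oxy]methyl}oxolan-2-one, via lithium enolate 10 (not isolated)
Conditions: LiN(i-Pr)2, THF, −78 °C; then CH2=NMe2+ I−, −78 to 0 °C
Reagents that add atoms: N,N-dimethylmethyleneiminium iodide, C=[N+](C)C.[I-]
Why: Mannich reaction of the lactone enolate with the iminium salt, anti to the C7 substituent (the C11 centre is destroyed later); the β-amino lactone is the masked α-methylene lactone and should resist nucleophiles, bases and double-bond migration through steps 6–14.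

Step 6
Reactants: 11
Product: 12 (2S,3S,4R)-4-[(dimethylamino)methyl]-3-(1,3-dioxolan-2-yl)-5-oxooxolane-2-carbaldehyde
Conditions: (COCl)2, DMSO, CH2Cl2, −78 °C; 11, −78 to −30 °C; Et3N, −78 to 0 °C
Reagents that add atoms: none
Why: Swern oxidation applied directly to the primary triethylsilyl ether (activated DMSO displaces the silyl group from oxygen) should give the C5 aldehyde without a separate deprotection; the low temperature protects the α-oxygenated centre C6.

Step 7
Reactants: 12; 6
Product: 13 (2E)-2-{[(2R,3S,4R)-4-[(dimethylamino)methyl]-3-(1,3-dioxolan-2-yl)-5-oxooxolan-2-yl]methylidene}-5-(2,2-dimethyl-1,3-dioxan-5-ylidene)pentanal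
Conditions: PhMe, 70 °C
Reagents that add atoms: none
Why: Wittig olefination with an α-branched formyl-stabilised ylide should place the CHO group (C15) trans to C6, which is the C4=C5 geometry with C3 and C6 cis that the ten-membered ring needs; no stereocentre is formed.

Step 8
Reactants: 13
Product: 14 (3R,4S,5R)-3-[(dimethylamino)methyl]-5-[(1E)-5-(2,2-dimethyl-1,3-dioxan-5-ylidene)-2-(hydroxymethyl)pent-1-en-1-yl]-4-(1,3-dioxolan-2-yl)oxolan-2-one
Conditions: NaBH4, CeCl3·7H2O, MeOH, −40 °C
Reagents that add atoms: none
Why: Luche 1,2-reduction of the only aldehyde; lactone, acetals and amine should be untouched.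

Step 9
Reactants: 14
Product: 15 (3R,4S,5R)-5-[(1E)-2-({[tert-butyl(diphenyl)silyl]oxy}methyl)-5-(2,2-dimethyl-1,3-dioxan-5-ylidene)pent-1-en-1-yl]-3-[(dimethylamino)methyl]-4-(1,3-dioxolan-2-yl)oxolan-2-one
Conditions: t-BuPh2SiCl, imidazole, DMF, rt
Reagents that add atoms: tert-butyl(chloro)diphenylsilane, CC(C)(C)[Si](Cl)(c1ccccc1)c1ccccc1
Why: Silylation of the primary allylic alcohol (O15) with a group that should survive aqueous acid, MnO2, CrCl2 and the later removal of the triethylsilyl ethers.

Step 10
Reactants: 15
Product: 16 (2R,3S,4R)-2-[(1E)-2-({[tert-butyl(diphenyl)silyl]oxy}methyl)-7-hydroxy-6-(hydroxymethyl)hepta-1,5-dien-1-yl]-4-[(dimethylamino)methyl]-5-oxooxolane-3-carbaldehyde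
Conditions: 1 M HCl (aq)/THF 1:3, rt; then NaHCO3
Reagents that add atoms: water, O
Why: Acid hydrolysis of both acetals in one operation gives the 2-alkylidenepropane-1,3-diol (O9-H, O14-H) and the C8 aldehyde; without the 11(13) double bond the formyl lactone has no conjugated isomer to fall into, and the trans arrangement at C7 is the stable one.

Step 11
Reactants: 16
Product: 17 (2R,3S,4R)-2-[(1E,5E)-2-({[tert-butyl(diphenyl)silyl]oxy}methyl)-6-formyl-7-hydroxyhepta-1,5-dien-1-yl]-4-[(dimethylamino)methyl]-5-oxooxolane-3-carbaldehyde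
Conditions: MnO2 (activated, 10 equiv), CH2Cl2, rt
Reagents that add atoms: none
Why: Allylic oxidation of one of the two hydroxymethyl arms on C10; the arms are equivalent for the route, the saturated aldehyde is inert, and the first CHO should slow oxidation of the second arm.

Step 12
Reactants: 17
Product: 18 (2R,3S,4R)-2-[(1E,5E)-2-({[tert-butyl(diphenyl)silyl]oxy}methyl)-6-formyl-7-[(triethylsilyl)oxy]hepta-1,5-dien-1-yl]-4-[(dimethylamino)methyl]-5-oxooxolane-3-carbaldehyde
Conditions: Et3SiCl, imidazole, CH2Cl2, 0 °C
Reagents that add atoms: chlorotriethylsilane, CC[Si](Cl)(CC)CC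
Why: Silylation of the remaining primary alcohol (O14), so that O8 is the only free hydroxyl after step 13.

Step 13
Reactants: 18
Product: 20 15-{[tert-butyl(diphenyl)silyl]oxy}-13-(dimethylamino)-8β-hydroxy-9α,14-bis[(triethylsilyl)oxy]-11β,13-dihydro-1(10)-cis,4-cis-germacra-1(10),4-dien-12,6α-olide, via siloxyallylchromium dichloride 19 (not isolated)
Conditions: CrCl2 (6 equiv), Et3SiCl (2.2 equiv), DMF/THF, slow addition of 18 (final 2 mM), 0 °C to rt; then pH 7 phosphate buffer
Reagents that add atoms: chlorotriethylsilane, CC[Si](Cl)(CC)CC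
Why: CrCl2 reduces the silyl-activated enal (C9=O conjugated with C10=C1) in two one-electron steps to the γ-siloxyallylchromium species 19 (trivalent chromium on C1, OSiEt3 on C9), while the saturated C8 aldehyde is not reduced and serves as the electrophile. Species 19 adds through its γ-carbon C9 to C8 in a six-membered Zimmerman–Traxler transition state; the closest known reaction type is the CrCl2/R3SiCl pinacol-type cross-coupling of enals and enones with aldehydes, which is also known intramolecularly for 2-methylene-α,ω-dicarbonyl compounds. The ten-membered carbocycle closes by a 10-endo addition in which the allyl unit C1–C10–C9 becomes part of the ring and the double bond returns to C1=C10. For C8/C9, the (Z)-siloxyallyl unit (OSiEt3 syn to C1, as α-branched enals give) with C7 equatorial should lead to the syn (threo) diol. For C8 relative to C7, ring formation requires the new bond gauche to C7–C6 and hence anti to C7–C11, and the allyl carbon then passes H-7 (Felkin–Anh), which should give 8β-OH. For C1=C10, C2 sits axial on C1 (1,2-strain with the CH2OSiEt3 group on C10 and the short C3–C4=C5–C6 tether), which should give the ring-cis bond. The step needs three selectivities: reduction of the enal and not the saturated aldehyde (intrinsic to divalent chromium), silicon on O9 with O8 left as the chromium alkoxide until work-up (the silyl group enters in the reduction step, so the two oxygens come out differentiated), and ring closure over oligomerisation (high dilution, with the cis C4=C5 bond and the trans-lactone as turn elements). The β-amino lactone, the silyl ethers and the C4=C5 bond should be inert to CrCl2.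

Step 14
Reactants: 20; 21 (S)-2-methylbutanoic acid
Product: 22 15-{[tert-butyl(diphenyl)silyl]oxy}-13-(dimethylamino)-8β-{[(2S)-2-methylbutanoyl]oxy}-9α,14-bis[(triethylsilyl)oxy]-11β,13-dihydro-1(10)-cis,4-cis-germacra-1(10),4-dien-12,6α-olide
Conditions: DCC, DMAP (0.2 equiv), CH2Cl2, 0 °C to rt
Reagents that add atoms: none
Why: Steglich esterification of the only free hydroxyl (O8); the acid brings its stereocentre from the chiral pool, and O9 is blocked as its silyl ether.

Step 15
Reactants: 22
Product: 24 15-{[tert-butyl(diphenyl)silyl]oxy}-8β-{[(2S)-2-methylbutanoyl]oxy}-9α,14-bis[(triethylsilyl)oxy]-1(10)-cis,4-cis-germacra-1(10),4,11(13)-trien-12,6α-olide, via trimethylammonium iodide 23 (not isolated)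
Conditions: MeI, MeCN, rt; then NaHCO3 (aq), rt
Reagents that add atoms: none
Why: Quaternisation of the amine followed by E1cB elimination across C11–C13 under bicarbonate should unmask the α-methylene lactone; esters and silyl ethers tolerate these conditions.

Step 16
Reactants: 24
Product: 25 15-{[tert-butyl(diphenyl)silyl]oxy}-9α,14-dihydroxy-8β-{[(2S)-2-methylbutanoyl]oxy}-1(10)-cis,4-cis-germacra-1(10),4,11(13)-trien-12,6α-olide
Conditions: HF·pyridine, pyridine, THF, 0 °C
Reagents that add atoms: none
Why: Fluoride cleavage of the two triethylsilyl ethers (O9, O14) should be much faster than that of the tert-butyldiphenylsilyl ether at O15; the buffered, non-basic medium limits acyl shift from O8 to O9.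

Step 17
Reactants: 25
Product: 26 15-{[tert-butyl(diphenyl)silyl]oxy}-9α-hydroxy-8β-{[(2S)-2-methylbutanoyl]oxy}-14-oxo-1(10)-cis,4-cis-germacra-1(10),4,11(13)-trien-12,6α-olide
Conditions: TEMPO (0.1 equiv), PhI(OAc)2 (1.1 equiv), CH2Cl2, rt
Reagents that add atoms: none
Why: Oxoammonium oxidation, selective for the primary allylic alcohol over the secondary O9-H, should give the C14 enal; CHO trans to C2 is also the thermodynamically preferred geometry of a 2-substituted enal.

Step 18
Reactants: 26
Product: 27 9α-acetoxy-15-{[tert-butyl(diphenyl)silyl]oxy}-8β-{[(2S)-2-methylbutanoyl]oxy}-14-oxo-1(10)-cis,4-cis-germacra-1(10),4,11(13)-trien-12,6α-olide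
Conditions: Ac2O, pyridine, CH2Cl2, 0 °C
Reagents that add atoms: acetic anhydride, CC(=O)OC(C)=O
Why: Acetylation of the secondary allylic O9-H; no nucleophilic catalyst is used, so that the allylic acetate next to the enal is not displaced in an SN2' sense.

Step 19
Reactants: 27
Product: 28 9α-acetoxy-15-hydroxy-8β-{[(2S)-2-methylbutanoyl]oxy}-14-oxo-1(10)-cis,4-cis-germacra-1(10),4,11(13)-trien-12,6α-olide (target, 6R,7S,8S,9S)
Conditions: HF·pyridine, pyridine, THF, 0 °C to rt
Reagents that add atoms: none
Why: Buffered fluoride cleavage of the tert-butyldiphenylsilyl ether should free O15-H without touching the enal, the esters or the α-methylene lactone.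

## Compound list

1 | butane-1,4-diylbis(triphenylphosphonium) dibromide | [Br-].[Br-].c1ccc(cc1)[P+](c1ccccc1)(c1ccccc1)CCCC[P+](c1ccccc1)(c1ccccc1)c1ccccc1 | starting material
2 | 2,2-dimethyl-1,3-dioxan-5-one | CC1(C)OCC(=O)CO1 | starting material
3 | mono-ylide of 1, [4-(triphenylphosphonio)butylidene]triphenylphosphorane bromide | [Br-].c1ccc(cc1)P(=CCCC[P+](c1ccccc1)(c1ccccc1)c1ccccc1)(c1ccccc1)c1ccccc1 | intermediate (not isolated)
4 | [4-(2,2-dimethyl-1,3-dioxan-5-ylidene)butyl]triphenylphosphonium bromide | [Br-].CC1(C)OCC(=CCCC[P+](c2ccccc2)(c2ccccc2)c2ccccc2)CO1 | intermediate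
5 | ylide of 4 | CC1(C)OCC(=CCCC=P(c2ccccc2)(c2ccccc2)c2ccccc2)CO1 | intermediate (not isolated)
6 | 5-(2,2-dimethyl-1,3-dioxan-5-ylidene)-2-(triphenyl-λ5-phosphanylidene)pentanal | CC1(C)OCC(=CCCC(C=O)=P(c2ccccc2)(c2ccccc2)c2ccccc2)CO1 | intermediate
7 | (S)-5-(hydroxymethyl)furan-2(5H)-one | O=C1O[C@H](CO)C=C1 | starting material
8 | (S)-5-{[(triethylsilyl)oxy]methyl}furan-2(5H)-one | O=C1O[C@H](CO[Si](CC)(CC)CC)C=C1 | intermediate
9 | (4S,5S)-4-(1,3-dioxolan-2-yl)-5-{[(triethylsilyl)oxy]methyl}oxolan-2-one | O=C1O[C@H](CO[Si](CC)(CC)CC)[C@@H](C2OCCO2)C1 | intermediate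
10 | lithium enolate of 9 | [Li+].[O-]C1=C[C@H](C2OCCO2)[C@@H](CO[Si](CC)(CC)CC)O1 | intermediate (not isolated)
11 | (3R,4S,5S)-3-[(dimethylamino)methyl]-4-(1,3-dioxolan-2-yl)-5-{[(triethylsilyl)oxy]methyl}oxolan-2-one | O=C1O[C@H](CO[Si](CC)(CC)CC)[C@@H](C2OCCO2)[C@@H]1CN(C)C | intermediate
12 | (2S,3S,4R)-4-[(dimethylamino)methyl]-3-(1,3-dioxolan-2-yl)-5-oxooxolane-2-carbaldehyde | O=C1O[C@H](C=O)[C@@H](C2OCCO2)[C@@H]1CN(C)C | intermediate
13 | enal from Wittig reaction (name in step 7) | O=C1O[C@H](/C=C(/C=O)CCC=C2COC(C)(C)OC2)[C@@H](C2OCCO2)[C@@H]1CN(C)C | intermediate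
14 | allylic alcohol (name in step 8) | O=C1O[C@H](/C=C(/CO)CCC=C2COC(C)(C)OC2)[C@@H](C2OCCO2)[C@@H]1CN(C)C | intermediate
15 | tert-butyldiphenylsilyl ether of 14 (name in step 9) | O=C1O[C@H](/C=C(/CO[Si](c2ccccc2)(c2ccccc2)C(C)(C)C)CCC=C2COC(C)(C)OC2)[C@@H](C2OCCO2)[C@@H]1CN(C)C | intermediate
16 | aldehyde diol (name in step 10) | O=C1O[C@H](/C=C(/CO[Si](c2ccccc2)(c2ccccc2)C(C)(C)C)CCC=C(CO)CO)[C@@H](C=O)[C@@H]1CN(C)C | intermediate
17 | hydroxy enal aldehyde (name in step 11) | O=C1O[C@H](/C=C(/CO[Si](c2ccccc2)(c2ccccc2)C(C)(C)C)CC/C=C(/C=O)CO)[C@@H](C=O)[C@@H]1CN(C)C | intermediate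
18 | dialdehyde, C8 aldehyde and C9 enal (name in step 12) | O=C1O[C@H](/C=C(/CO[Si](c2ccccc2)(c2ccccc2)C(C)(C)C)CC/C=C(/C=O)CO[Si](CC)(CC)CC)[C@@H](C=O)[C@@H]1CN(C)C | intermediate
19 | γ-siloxyallylchromium dichloride (Cr on C1, configuration at C1 labile) | O=C1O[C@H](/C=C(/CO[Si](c2ccccc2)(c2ccccc2)C(C)(C)C)CCC([Cr](Cl)Cl)/C(CO[Si](CC)(CC)CC)=C\O[Si](CC)(CC)CC)[C@@H](C=O)[C@@H]1CN(C)C | intermediate (not isolated)
20 | macrocyclic 8β-ol (name in step 13) | CN(C)C[C@@H]1C(=O)O[C@@H]2/C=C(/CO[Si](c3ccccc3)(c3ccccc3)C(C)(C)C)CC/C=C(/CO[Si](CC)(CC)CC)[C@H](O[Si](CC)(CC)CC)[C@@H](O)[C@@H]12 | intermediate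
21 | (S)-2-methylbutanoic acid | CC[C@H](C)C(O)=O | starting material
22 | 8β-(2-methylbutanoate) (name in step 14) | CN(C)C[C@@H]1C(=O)O[C@@H]2/C=C(/CO[Si](c3ccccc3)(c3ccccc3)C(C)(C)C)CC/C=C(/CO[Si](CC)(CC)CC)[C@H](O[Si](CC)(CC)CC)[C@@H](OC(=O)[C@@H](C)CC)[C@@H]12 | intermediate
23 | trimethylammonium iodide of 22 | [I-].C[N+](C)(C)C[C@@H]1C(=O)O[C@@H]2/C=C(/CO[Si](c3ccccc3)(c3ccccc3)C(C)(C)C)CC/C=C(/CO[Si](CC)(CC)CC)[C@H](O[Si](CC)(CC)CC)[C@@H](OC(=O)[C@@H](C)CC)[C@@H]12 | intermediate (not isolated)
24 | α-methylene lactone (name in step 15) | C=C1C(=O)O[C@@H]2/C=C(/CO[Si](c3ccccc3)(c3ccccc3)C(C)(C)C)CC/C=C(/CO[Si](CC)(CC)CC)[C@H](O[Si](CC)(CC)CC)[C@@H](OC(=O)[C@@H](C)CC)[C@@H]12 | intermediate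
25 | 9α,14-diol (name in step 16) | C=C1C(=O)O[C@@H]2/C=C(/CO[Si](c3ccccc3)(c3ccccc3)C(C)(C)C)CC/C=C(/CO)[C@H](O)[C@@H](OC(=O)[C@@H](C)CC)[C@@H]12 | intermediate
26 | 14-al 9α-ol (name in step 17) | C=C1C(=O)O[C@@H]2/C=C(/CO[Si](c3ccccc3)(c3ccccc3)C(C)(C)C)CC/C=C(/C=O)[C@H](O)[C@@H](OC(=O)[C@@H](C)CC)[C@@H]12 | intermediate
27 | 9α-acetate, 15-silyl ether (name in step 18) | C=C1C(=O)O[C@@H]2/C=C(/CO[Si](c3ccccc3)(c3ccccc3)C(C)(C)C)CC/C=C(/C=O)[C@H](OC(C)=O)[C@@H](OC(=O)[C@@H](C)CC)[C@@H]12 | intermediate
28 | 9α-acetoxy-15-hydroxy-8β-{[(2S)-2-methylbutanoyl]oxy}-14-oxo-1(10)-cis,4-cis-germacra-1(10),4,11(13)-trien-12,6α-olide | C=C1C(=O)O[C@@H]2/C=C(/CO)CC/C=C(/C=O)[C@H](OC(C)=O)[C@@H](OC(=O)[C@@H](C)CC)[C@@H]12 | target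

## Step count and least certain steps

Total step count: 19. Longest linear sequence: 17 (steps 3–19 from 7; the branch 1/2 to 6 joins at step 7).

**Step 13 (key step).** Most likely to go wrong: poor facial selectivity at the C8 aldehyde. The Felkin preference rests only on the ring-imposed rotamer about C7–C8, and a 1,3-diaxial contact between OSiEt3 and C2 in the favoured chair could shift the reaction to the chair with C7 axial, which gives the 8α-alcohol. Oligomerisation is the second concern and is met by dilution. Fallback: setting out from 18, the cyclisation is run as before and the 8α-hydroxy epimer F1 is esterified with 21 under Mitsunobu conditions (PPh3, DIAD, PhMe, 0 °C). This inverts C8 in the ester-forming step and comes back to the route at 22.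

**Step 1.** Most likely to go wrong: enolisation of the α,α'-dioxygenated ketone by the basic ylide and double olefination of the bis-salt. Fallback: setting out from 2, vinylmagnesium bromide gives the tertiary allylic alcohol F2. A Johnson–Claisen rearrangement (MeC(OEt)3, cat. propionic acid, 140 °C) then gives ester F3 and forms C1=C10 by a sigmatropic shift, not an olefination. LiAlH4 gives alcohol F4, CBr4/PPh3 gives bromide F5, and PPh3 in MeCN returns to the route at 4.

**Step 11.** Most likely to go wrong: over-oxidation of the second hydroxymethyl arm, or a stalled heterogeneous oxidation. Fallback: setting out from 16, one arm is silylated first (Et3SiCl 1 equiv, imidazole, −40 °C) to the mono-silyl ether F6, and the other arm is then oxidised with Dess–Martin periodinane. Either double-bond isomer of F6 ends at 18 once the enal geometry has equilibrated, so the sequence comes back to the route at 18 and bypasses 17.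

**Step 16.** Most likely to go wrong: 1,2-acyl shift of the 2-methylbutanoyl group from O8 to the freed O9-H, here or during steps 17–18. Fallback: setting out from 24, only the primary silyl ether is cleaved (PPTS, MeOH, 0 °C) to F7. C14 is oxidised (TEMPO, PhI(OAc)2) to F8 with O9 still silylated. The secondary silyl ether is then cleaved with HF·pyridine in the presence of Ac2O/pyridine, so that O9-H is acetylated as it forms, and the route is rejoined at 27.

## Further compounds

F1 | step 13 | 8α-hydroxy epimer of 20 | CN(C)C[C@@H]1C(=O)O[C@@H]2/C=C(/CO[Si](c3ccccc3)(c3ccccc3)C(C)(C)C)CC/C=C(/CO[Si](CC)(CC)CC)[C@H](O[Si](CC)(CC)CC)[C@H](O)[C@@H]12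
F2 | step 1 | 2,2-dimethyl-5-vinyl-1,3-dioxan-5-ol | CC1(C)OCC(O)(C=C)CO1
F3 | step 1 | ethyl 4-(2,2-dimethyl-1,3-dioxan-5-ylidene)butanoate | CCOC(=O)CCC=C1COC(C)(C)OC1
F4 | step 1 | 4-(2,2-dimethyl-1,3-dioxan-5-ylidene)butan-1-ol | OCCCC=C1COC(C)(C)OC1
F5 | step 1 | 5-(4-bromobutylidene)-2,2-dimethyl-1,3-dioxane | BrCCCC=C1COC(C)(C)OC1
F6 | step 11 | mono-triethylsilyl ether of diol 16 (one double-bond isomer drawn) | O=C1O[C@H](/C=C(/CO[Si](c2ccccc2)(c2ccccc2)C(C)(C)C)CC/C=C(/CO)CO[Si](CC)(CC)CC)[C@@H](C=O)[C@@H]1CN(C)C
F7 | step 16 | 14-hydroxy-9α-[(triethylsilyl)oxy] analogue of 25 | C=C1C(=O)O[C@@H]2/C=C(/CO[Si](c3ccccc3)(c3ccccc3)C(C)(C)C)CC/C=C(/CO)[C@H](O[Si](CC)(CC)CC)[C@@H](OC(=O)[C@@H](C)CC)[C@@H]12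
F8 | step 16 | 14-oxo-9α-[(triethylsilyl)oxy] analogue of 26 | C=C1C(=O)O[C@@H]2/C=C(/CO[Si](c3ccccc3)(c3ccccc3)C(C)(C)C)CC/C=C(/C=O)[C@H](O[Si](CC)(CC)CC)[C@@H](OC(=O)[C@@H](C)CC)[C@@H]12
A1 | alternative 1 | ω-formyl allylic bromide: methyl (Z)-2-(bromomethyl)enoate with C6 enal, 8-(2-methylbutanoate), 9-acetate, 14,15-bis(tert-butyldimethylsilyl) ethers | O=C/C=C(/CO[Si](C)(C)C(C)(C)C)CC/C=C(/CO[Si](C)(C)C(C)(C)C)[C@H](OC(C)=O)[C@@H](OC(=O)[C@@H](C)CC)/C=C(/C(=O)OC)CBr
A2 | alternative 2 | metathesis diene: lactone with C1 vinyl terminus and C10 methylidene | C=C1C(=O)O[C@H](/C=C(/CO[Si](c2ccccc2)(c2ccccc2)C(C)(C)C)CCC=C)[C@H]1[C@H](OC(=O)[C@@H](C)CC)[C@@H](OC(C)=O)C(=C)CO[Si](CC)(CC)CC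
A3 | alternative 3 | 1-vinyl-2-alkenylcyclohexanol (C10 carbinol; 8,9-acetonide, 6-PMB ether, 7-isopropenyl) | C=C[C@]1(O)[C@@H]2OC(C)(C)O[C@H]2[C@@H](C(C)=C)[C@H](OCc2ccc(OC)cc2)[C@H]1C(=C)CO[Si](C)(C)C(C)(C)C
A4 | alternative 3 | cyclodec-5-enone from oxy-Cope rearrangement (C10 ketone, ring-trans C4=C5) | O=C1CCC/C(CO[Si](C)(C)C(C)(C)C)=C/[C@@H](OCc2ccc(OC)cc2)[C@H](C(C)=C)[C@@H]2OC(C)(C)O[C@@H]12
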